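**Retrosynthetic overview**

1. The target comes from the C8 bromide 28 by CuI-catalysed methoxylation; the C8 oxygen is carried as bromine because an alkoxy group on C8 would steer opening of the oxygen bridge toward C6–O cleavage and would be acid-labile in the furan and in the cycloadduct.
2. Feature: rings A and B share the C4a–C8a bond. A 2-alkyl-3-bromofuran holds C8a, C8, C7, C6 and the future C6 oxygen, an aryl alkyne holds C4a and C5 with the naphthyl already on C5, and the chain C1–N2–C3–C4 joins them. One intramolecular furan–alkyne [4+2] cycloaddition (C4a–C8a and C5–C6) followed by opening of the bridge at C8a closes rings B and A together.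
3. Precursor 25 comes from Sonogashira coupling (C5–C1') of naphthyl iodide 24 with alkyne 15; the C4–C4a bond comes from acetylide opening of cyclic sulfamidate 10.
4. The N–C3 bond is made by SN2 inversion of (R)-lactate triflate 7 with (R)-amine 5 (C1 set by sulfinimine addition), which gives the unlike (1R,3S) pair directly.
5. Ring order: the two naphthalene rings first (aryne insertion into acetylacetone, aldol aromatisation), then rings A and B at once in the key step.

Key step: step 16

Assumption: the SMILES fixes C1 (R) and C3 (S) but not the sense of the C5–C1' biaryl axis, so the axis is treated as unspecified and is not controlled; atom numbers are those of the tetrahydroisoquinoline, primed numbers those of the naphthalene.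

**Route**

Step 1
Reactants: 1 3-bromofuran-2-carbaldehyde; 2 (S)-2-methylpropane-2-sulfinamide
Product: 3 (S,E)-N-[(3-bromofuran-2-yl)methylidene]-2-methylpropane-2-sulfinamide
Conditions: pyrrolidine (10 mol%), 4 Å MS, CH2Cl2, rt
Reagents that add atoms: none
Why: Amine-catalysed condensation of an aldehyde with tert-butanesulfinamide (Ellman imine formation) should give the (E)-sulfinyl aldimine without touching the sulfur centre.

Step 2
Reactants: 3 (S,E)-N-[(3-bromofuran-2-yl)methylidene]-2-methylpropane-2-sulfinamide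
Product: 4 (S)-N-[(1R)-1-(3-bromofuran-2-yl)ethyl]-2-methylpropane-2-sulfinamide
Conditions: MeMgBr, CH2Cl2, −48 °C; aq. NH4Cl
Reagents that add atoms: methylmagnesium bromide, C[Mg]Br
Why: Ellman 1,2-addition: in CH2Cl2 the Grignard reagent should add through the six-membered, magnesium-bridged chair transition state with the tert-butyl group equatorial, which from the (S)-sulfinyl imine delivers methyl to the face that makes C1 (R); the minor diastereomer would be removed by chromatography.

Step 3
Reactants: 4 (S)-N-[(1R)-1-(3-bromofuran-2-yl)ethyl]-2-methylpropane-2-sulfinamide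
Product: 5 (1R)-1-(3-bromofuran-2-yl)ethan-1-amine
Conditions: HCl (4 M in dioxane), MeOH, 0 °C → rt; aq. NaOH
Reagents that add atoms: none
Why: Acidic methanolysis of the N–S bond (sulfinamide cleavage) should free the primary amine, and the bromofuran is deactivated enough to survive the acid and keep the C–N centre intact.

Step 4
Reactants: 6 methyl (R)-lactate
Product: 7 methyl (2R)-2-{[(trifluoromethyl)sulfonyl]oxy}propanoate
Conditions: Tf2O, 2,6-lutidine, CH2Cl2, −78 → 0 °C
Reagents that add atoms: trifluoromethanesulfonic anhydride, O=S(=O)(OS(=O)(=O)C(F)(F)F)C(F)(F)F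
Why: O-Triflation of the α-hydroxy ester breaks only the O–H bond, so the configuration is retained.

Step 5
Reactants: 5 (1R)-1-(3-bromofuran-2-yl)ethan-1-amine; 7 methyl (2R)-2-{[(trifluoromethyl)sulfonyl]oxy}propanoate
Product: 8 methyl (2S)-2-{[(1R)-1-(3-bromofuran-2-yl)ethyl]amino}propanoate
Conditions: 2,6-lutidine, CH2Cl2, 0 °C → rt
Reagents that add atoms: none
Why: SN2 displacement of an α-triflyloxy ester by a primary amine, a substitution that proceeds with clean inversion even for α-branched amines, should set C3 as (S) and so give the unlike (R,S) secondary amine.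

Step 6
Reactants: 8 methyl (2S)-2-{[(1R)-1-(3-bromofuran-2-yl)ethyl]amino}propanoate
Product: 9 (2S)-2-{[(1R)-1-(3-bromofuran-2-yl)ethyl]amino}propan-1-ol
Conditions: LiAlH4, THF, 0 °C; Fieser work-up
Reagents that add atoms: none
Why: Hydride reduction of the ester to the primary alcohol at 0 °C should leave the α-amino stereocentre and the furyl bromide untouched.

Step 7
Reactants: 9 (2S)-2-{[(1R)-1-(3-bromofuran-2-yl)ethyl]amino}propan-1-ol
Product: 10 (4S)-3-[(1R)-1-(3-bromofuran-2-yl)ethyl]-4-methyl-1,2,3-oxathiazolidine 2,2-dioxide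
Conditions: SO2Cl2, Et3N, CH2Cl2, −78 °C → rt
Reagents that add atoms: sulfuryl chloride, O=S(=O)(Cl)Cl
Why: Cyclic sulfamidate formation from a 1,2-amino alcohol with a bulky N-substituent; the one-step method with SO2Cl2 is chosen because the furan would not be safe in a RuO4 oxidation of the sulfamidite.

Step 8
Reactants: 10 (4S)-3-[(1R)-1-(3-bromofuran-2-yl)ethyl]-4-methyl-1,2,3-oxathiazolidine 2,2-dioxide; 11 ethynyltrimethylsilane
Product: 14 (2S)-N-[(1R)-1-(3-bromofuran-2-yl)ethyl]pent-4-yn-2-amine, via N-sulfamic acid 12 (not isolated), via C-silyl amine 13 (not isolated)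
Conditions: 11, n-BuLi, THF, −78 °C; 10, −78 °C → rt; 2 M aq. HCl, rt; K2CO3, MeOH, rt
Reagents that add atoms: none
Why: The lithium acetylide should open the cyclic sulfamidate by SN2 attack at the primary C–O carbon (the nitrogen is masked as a sulfamate, so no aziridinium ion can form), after which aqueous acid hydrolyses the N-sulfamic acid and methanolysis removes the C-silyl group; C3 is not involved and stays (S).

Step 9
Reactants: 14 (2S)-N-[(1R)-1-(3-bromofuran-2-yl)ethyl]pent-4-yn-2-amine
Product: 15 (2S)-N-[(1R)-1-(3-bromofuran-2-yl)ethyl]-N-methylpent-4-yn-2-amine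
Conditions: aq. CH2O, NaBH(OAc)3, AcOH, ClCH2CH2Cl, rt
Reagents that add atoms: formaldehyde, C=O
Why: Reductive amination with formaldehyde (iminium formation, hydride reduction) should methylate the hindered secondary amine without any risk of quaternisation.

Step 10
Reactants: 16 3-methoxy-2-(trimethylsilyl)phenyl trifluoromethanesulfonate; 17 acetylacetone
Product: 19 1-(2-acetyl-3-methoxyphenyl)propan-2-one, via 3-methoxybenzyne 18 (not isolated)
Conditions: CsF, MeCN, 80 °C
Reagents that add atoms: none
Why: Aryne acyl-alkylation: fluoride releases the aryne, the diketone enolate carbon adds at the aryne carbon remote from OMe, and the aryl anion next to OMe attacks a ketone and the cyclobutoxide fragments, which inserts the aryne into the C–C bond with the acetyl group beside OMe.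

Step 11
Reactants: 19 1-(2-acetyl-3-methoxyphenyl)propan-2-one
Product: 20 8-methoxy-3-methylnaphthalen-1-ol
Conditions: NaOMe, MeOH, 65 °C; aq. HCl
Reagents that add atoms: none
Why: Intramolecular aldol condensation of the aryl methyl ketone enolate onto the unhindered aliphatic ketone, then dehydration and tautomerisation, should give the 3-methyl-1-naphthol, since the other closure onto the hindered aryl ketone would force methyl and methoxy into a peri relationship.

Step 12
Reactants: 20 8-methoxy-3-methylnaphthalen-1-ol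
Product: 21 8-methoxy-3-methylnaphthalen-1-yl acetate
Conditions: Ac2O, pyridine, DMAP (cat.), CH2Cl2, rt
Reagents that add atoms: acetic anhydride, CC(=O)OC(C)=O
Why: O-Acylation of the naphthol lowers the electron density of the methyl-bearing ring, so that the next electrophile goes to the methoxy-bearing ring.

Step 13
Reactants: 21 8-methoxy-3-methylnaphthalen-1-yl acetate
Product: 22 5-iodo-8-methoxy-3-methylnaphthalen-1-yl acetate
Conditions: NIS, TFA (cat.), MeCN, 0 °C → rt
Reagents that add atoms: N-iodosuccinimide, O=C1CCC(=O)N1I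
Why: Electrophilic aromatic iodination should occur at C5, the α position para to the methoxy group, which is the most activated site once the other ring carries the acetoxy group.

Step 14
Reactants: 22 5-iodo-8-methoxy-3-methylnaphthalen-1-yl acetate
Product: 24 1-iodo-4,5-dimethoxy-7-methylnaphthalene, via iodonaphthol 23 (not isolated)
Conditions: K2CO3, MeOH, rt; then MeI, DMF, 40 °C
Reagents that add atoms: iodomethane, CI
Why: Methanolysis of the aryl acetate followed by Williamson O-methylation of the naphthoxide in the same flask.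

Step 15
Reactants: 15 (2S)-N-[(1R)-1-(3-bromofuran-2-yl)ethyl]-N-methylpent-4-yn-2-amine; 24 1-iodo-4,5-dimethoxy-7-methylnaphthalene
Product: 25 (2S)-N-[(1R)-1-(3-bromofuran-2-yl)ethyl]-5-(4,5-dimethoxy-7-methylnaphthalen-1-yl)-N-methylpent-4-yn-2-amine
Conditions: PdCl2(PPh3)2, CuI, Et3N, THF, 40 °C
Reagents that add atoms: none
Why: Sonogashira coupling; the aryl iodide should add oxidatively to zerovalent palladium far faster than the furyl bromide at this temperature.

Step 16
Reactants: 25 (2S)-N-[(1R)-1-(3-bromofuran-2-yl)ethyl]-5-(4,5-dimethoxy-7-methylnaphthalen-1-yl)-N-methylpent-4-yn-2-amine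
Product: 27 (1R,3S)-8-bromo-5-(4,5-dimethoxy-7-methylnaphthalen-1-yl)-1,2,3-trimethyl-1,2,3,4-tetrahydroisoquinolin-6-ol, via oxanorbornadiene 26 (not isolated)
Conditions: o-C6H4Cl2, BHT (cat.), 200 °C, sealed tube; then TFA, CH2Cl2, 0 °C → rt; aq. NaHCO3
Reagents that add atoms: none
Why: Proposed new method: on heating, the 2-alkyl-3-bromofuran (C8a, C8, C7, C6 and the ring oxygen) should add as the diene across the tethered aryl alkyne (C4a≡C5) in a concerted intramolecular [4+2] cycloaddition that forms C4a–C8a and C5–C6 and gives the 7-oxanorbornadiene 26; the closest known reaction type is the intramolecular Diels–Alder reaction of furans with tethered alkynes, which gives fused phenols after opening of the oxygen bridge and is favoured by a halogen on the furan, but an unactivated internal aryl alkyne on a four-atom amine tether lies outside it. Ring B closes in the fused (type 1) mode as a six-membered ring through the C1–N2–C3–C4 tether, whose three branch points (C1-Me, N-Me, C3-Me) favour the folded conformer, and ring A is the six-membered carbocycle of the cycloadduct, at first bridged by oxygen between C8a and C6. TFA then protonates the bridge oxygen, the C8a–O bond ionises to a tertiary cation that is delocalised through C4a=C5 onto C5 next to the 4-methoxynaphthyl group, and loss of the C6 proton gives the C6 phenol irreversibly. The tether leaves no regiochemical choice in the cycloaddition, and the direction of bridge opening is secured by the substrate: C8 carries bromine, not a π-donor oxygen that would stabilise the cation from C6–O cleavage and leave the oxygen on the quaternary C8a, and only C6 bears a hydrogen that can be lost. The two bridgehead centres of 26 are transient and disappear on aromatisation, C1 and C3 are not involved, and the C5–C1' axis is expected to form as both atropisomers.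

Step 17
Reactants: 27 (1R,3S)-8-bromo-5-(4,5-dimethoxy-7-methylnaphthalen-1-yl)-1,2,3-trimethyl-1,2,3,4-tetrahydroisoquinolin-6-ol
Product: 28 (1R,3S)-8-bromo-5-(4,5-dimethoxy-7-methylnaphthalen-1-yl)-6-methoxy-1,2,3-trimethyl-1,2,3,4-tetrahydroisoquinoline
Conditions: TMSCHN2, iPr2NEt, MeOH–MeCN, rt
Reagents that add atoms: (trimethylsilyl)diazomethane, C[Si](C)(C)C=[N+]=[N-]
Why: O-Methylation of the phenol with (trimethylsilyl)diazomethane in methanol should not alkylate the tertiary amine.

Step 18
Reactants: 28 (1R,3S)-8-bromo-5-(4,5-dimethoxy-7-methylnaphthalen-1-yl)-6-methoxy-1,2,3-trimethyl-1,2,3,4-tetrahydroisoquinoline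
Product: 29 (1R,3S)-5-(4,5-dimethoxy-7-methylnaphthalen-1-yl)-6,8-dimethoxy-1,2,3-trimethyl-1,2,3,4-tetrahydroisoquinoline
Conditions: NaOMe, CuI (20 mol%), MeOH–DMF, 110 °C
Reagents that add atoms: sodium methoxide, [Na+].[O-]C
Why: Ullmann-type CuI-catalysed C–O coupling of the aryl bromide with methoxide should replace bromine at C8 by methoxy, possibly helped by the neighbouring benzylic amine as a ligand, and no stereocentre is at risk under these conditions.

**Compound list**

1 | 3-bromofuran-2-carbaldehyde | O=Cc1occc1Br | starting material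
2 | (S)-2-methylpropane-2-sulfinamide | CC(C)(C)[S@@](N)=O | starting material
3 | (S,E)-N-[(3-bromofuran-2-yl)methylidene]-2-methylpropane-2-sulfinamide | CC(C)(C)[S@@](/N=C/c1occc1Br)=O | intermediate
4 | (S)-N-[(1R)-1-(3-bromofuran-2-yl)ethyl]-2-methylpropane-2-sulfinamide | CC(C)(C)[S@@](N[C@H](C)c1occc1Br)=O | intermediate
5 | (1R)-1-(3-bromofuran-2-yl)ethan-1-amine | N[C@H](C)c1occc1Br | intermediate
6 | methyl (R)-lactate | C[C@@H](O)C(=O)OC | starting material
7 | methyl (2R)-2-{[(trifluoromethyl)sulfonyl]oxy}propanoate | C[C@@H](OS(=O)(=O)C(F)(F)F)C(=O)OC | intermediate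
8 | methyl (2S)-2-{[(1R)-1-(3-bromofuran-2-yl)ethyl]amino}propanoate | C[C@H](N[C@H](C)c1occc1Br)C(=O)OC | intermediate
9 | (2S)-2-{[(1R)-1-(3-bromofuran-2-yl)ethyl]amino}propan-1-ol | C[C@H](N[C@H](C)c1occc1Br)CO | intermediate
10 | (4S)-3-[(1R)-1-(3-bromofuran-2-yl)ethyl]-4-methyl-1,2,3-oxathiazolidine 2,2-dioxide | C[C@H]1COS(=O)(=O)N1[C@H](C)c1occc1Br | intermediate
11 | ethynyltrimethylsilane | C#C[Si](C)(C)C | starting material
12 | N-[(1R)-1-(3-bromofuran-2-yl)ethyl]-N-[(2S)-5-(trimethylsilyl)pent-4-yn-2-yl]sulfamic acid | C[C@@H](CC#C[Si](C)(C)C)N([C@H](C)c1occc1Br)S(=O)(=O)O | intermediate (not isolated)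
13 | (2S)-N-[(1R)-1-(3-bromofuran-2-yl)ethyl]-5-(trimethylsilyl)pent-4-yn-2-amine | C[C@@H](CC#C[Si](C)(C)C)N[C@H](C)c1occc1Br | intermediate (not isolated)
14 | (2S)-N-[(1R)-1-(3-bromofuran-2-yl)ethyl]pent-4-yn-2-amine | C[C@@H](CC#C)N[C@H](C)c1occc1Br | intermediate
15 | (2S)-N-[(1R)-1-(3-bromofuran-2-yl)ethyl]-N-methylpent-4-yn-2-amine | C[C@@H](CC#C)N(C)[C@H](C)c1occc1Br | intermediate
16 | 3-methoxy-2-(trimethylsilyl)phenyl trifluoromethanesulfonate | COc1cccc(OS(=O)(=O)C(F)(F)F)c1[Si](C)(C)C | starting material
17 | acetylacetone | CC(=O)CC(C)=O | starting material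
18 | 3-methoxybenzyne | COC1=CC=CC#C1 | intermediate (not isolated)
19 | 1-(2-acetyl-3-methoxyphenyl)propan-2-one | COc1cccc(CC(C)=O)c1C(C)=O | intermediate
20 | 8-methoxy-3-methylnaphthalen-1-ol | COc1cccc2cc(C)cc(O)c12 | intermediate
21 | 8-methoxy-3-methylnaphthalen-1-yl acetate | COc1cccc2cc(C)cc(OC(C)=O)c12 | intermediate
22 | 5-iodo-8-methoxy-3-methylnaphthalen-1-yl acetate | COc1ccc(I)c2cc(C)cc(OC(C)=O)c12 | intermediate
23 | 5-iodo-8-methoxy-3-methylnaphthalen-1-ol | COc1ccc(I)c2cc(C)cc(O)c12 | intermediate (not isolated)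
24 | 1-iodo-4,5-dimethoxy-7-methylnaphthalene | COc1ccc(I)c2cc(C)cc(OC)c12 | intermediate
25 | (2S)-N-[(1R)-1-(3-bromofuran-2-yl)ethyl]-5-(4,5-dimethoxy-7-methylnaphthalen-1-yl)-N-methylpent-4-yn-2-amine (key-step precursor) | Brc1ccoc1[C@@H](C)N(C)[C@@H](C)CC#Cc1ccc(OC)c2c(OC)cc(C)cc12 | intermediate
26 | (1R,3S)-8-bromo-5-(4,5-dimethoxy-7-methylnaphthalen-1-yl)-1,2,3-trimethyl-1,2,3,4-tetrahydro-6H-6,8a-epoxyisoquinoline (oxygen-bridged cycloadduct, bridge configuration not defined) | C[C@H]1N(C)[C@@H](C)CC2=C(c3ccc(OC)c4c(OC)cc(C)cc34)C3OC21C(Br)=C3 | intermediate (not isolated)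
27 | (1R,3S)-8-bromo-5-(4,5-dimethoxy-7-methylnaphthalen-1-yl)-1,2,3-trimethyl-1,2,3,4-tetrahydroisoquinolin-6-ol (key-step product) | Oc1cc(Br)c2c(c1-c1ccc(OC)c3c(OC)cc(C)cc13)C[C@H](C)N(C)[C@@H]2C | intermediate
28 | (1R,3S)-8-bromo-5-(4,5-dimethoxy-7-methylnaphthalen-1-yl)-6-methoxy-1,2,3-trimethyl-1,2,3,4-tetrahydroisoquinoline | COc1cc(Br)c2c(c1-c1ccc(OC)c3c(OC)cc(C)cc13)C[C@H](C)N(C)[C@@H]2C | intermediate
29 | (1R,3S)-5-(4,5-dimethoxy-7-methylnaphthalen-1-yl)-6,8-dimethoxy-1,2,3-trimethyl-1,2,3,4-tetrahydroisoquinoline | COc1cc(OC)c2c(c1-c1ccc(OC)c3c(OC)cc(C)cc13)C[C@H](C)N(C)[C@@H]2C | target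

**Step count and risks**

Total step count: 18. Longest linear sequence: 12 steps (steps 1–3, 5–9, 15–18).

Steps most likely to fail:

1. Step 16 (proposed new method). The unactivated aryl alkyne on a four-atom tether may not undergo cycloaddition below the temperature at which the furan amine decomposes, the adduct may revert, or the bridge may ionise toward C6 and rearrange instead of aromatising. Fallback by known chemistry, setting out from iodide 24 and coming back at target 29: the C5–C1' bond would be made by cross-coupling onto a preformed isoquinoline.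
   - Miyaura borylation of 24 (B2pin2, PdCl2(dppf), KOAc, dioxane, 80 °C) would give 2-(4,5-dimethoxy-7-methylnaphthalen-1-yl)-4,4,5,5-tetramethyl-1,3,2-dioxaborolane F1.
   - Separately, 3,5-dimethoxyphenylmagnesium bromide and (R)-propylene oxide (CuI cat., THF) would give (2R)-1-(3,5-dimethoxyphenyl)propan-2-ol F2.
   - Mitsunobu azidation with inversion (DPPA, DIAD, PPh3) would give 1-[(2S)-2-azidopropyl]-3,5-dimethoxybenzene F3.
   - Hydrogenation in the presence of Ac2O (H2, Pd/C, EtOAc) would give N-[(2S)-1-(3,5-dimethoxyphenyl)propan-2-yl]acetamide F4.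
   - Bischler–Napieralski closure (POCl3, MeCN, reflux) would give (3S)-6,8-dimethoxy-1,3-dimethyl-3,4-dihydroisoquinoline F5.
   - NaBH4 in MeOH should reduce the imine from the face opposite the C3 methyl group to the cis amine (1R,3S)-6,8-dimethoxy-1,3-dimethyl-1,2,3,4-tetrahydroisoquinoline F6.
   - Reductive methylation (CH2O, NaBH(OAc)3) would give (1R,3S)-6,8-dimethoxy-1,2,3-trimethyl-1,2,3,4-tetrahydroisoquinoline F7.
   - Iodination at C5 (NIS, TFA, MeCN) would give (1R,3S)-5-iodo-6,8-dimethoxy-1,2,3-trimethyl-1,2,3,4-tetrahydroisoquinoline F8.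
   - Suzuki coupling of F1 with F8 (Pd2(dba)3, SPhos, K3PO4, toluene–H2O, 100 °C) would give 29.

2. Step 7. The chlorosulfonylated amino alcohol may close at carbon (aziridine formation) or be substituted by chloride instead of closing at sulfur. Fallback, setting out from amino alcohol 9 and coming back at amine 14: intramolecular Mitsunobu cyclisation (PPh3, DIAD, THF) would give (2S)-1-[(1R)-1-(3-bromofuran-2-yl)ethyl]-2-methylaziridine F9. BF3·OEt2-assisted opening of F9 at its CH2 carbon with lithium (trimethylsilyl)acetylide (THF, −78 °C) would give the C-silyl amine 13, and K2CO3 in MeOH would then give 14.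

3. Step 18. Oxidative addition at the hindered, electron-rich C8–Br bond may stall, or hydrodebromination may compete with C–O coupling. Fallback, setting out from bromide 28 and coming back at target 29: hydroxylation with hydroxide (Pd2(dba)3, tBuXPhos, KOH, dioxane–H2O, 100 °C) would give (1R,3S)-5-(4,5-dimethoxy-7-methylnaphthalen-1-yl)-6-methoxy-1,2,3-trimethyl-1,2,3,4-tetrahydroisoquinolin-8-ol F10, and O-methylation of F10 with TMSCHN2 in MeOH would give 29.

**Further compounds**

F1 | step 16 | 2-(4,5-dimethoxy-7-methylnaphthalen-1-yl)-4,4,5,5-tetramethyl-1,3,2-dioxaborolane | COc1ccc(B2OC(C)(C)C(C)(C)O2)c2cc(C)cc(OC)c12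
F2 | step 16 | (2R)-1-(3,5-dimethoxyphenyl)propan-2-ol | C[C@@H](O)Cc1cc(OC)cc(OC)c1
F3 | step 16 | 1-[(2S)-2-azidopropyl]-3,5-dimethoxybenzene | C[C@H](N=[N+]=[N-])Cc1cc(OC)cc(OC)c1
F4 | step 16 | N-[(2S)-1-(3,5-dimethoxyphenyl)propan-2-yl]acetamide | C[C@H](NC(C)=O)Cc1cc(OC)cc(OC)c1
F5 | step 16 | (3S)-6,8-dimethoxy-1,3-dimethyl-3,4-dihydroisoquinoline | CC1=N[C@@H](C)Cc2cc(OC)cc(OC)c12
F6 | step 16 | (1R,3S)-6,8-dimethoxy-1,3-dimethyl-1,2,3,4-tetrahydroisoquinoline | C[C@H]1N[C@@H](C)Cc2cc(OC)cc(OC)c12
F7 | step 16 | (1R,3S)-6,8-dimethoxy-1,2,3-trimethyl-1,2,3,4-tetrahydroisoquinoline | C[C@H]1N(C)[C@@H](C)Cc2cc(OC)cc(OC)c12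
F8 | step 16 | (1R,3S)-5-iodo-6,8-dimethoxy-1,2,3-trimethyl-1,2,3,4-tetrahydroisoquinoline | C[C@H]1N(C)[C@@H](C)Cc2c(I)c(OC)cc(OC)c12
F9 | step 7 | (2S)-1-[(1R)-1-(3-bromofuran-2-yl)ethyl]-2-methylaziridine | C[C@H]1CN1[C@H](C)c1occc1Br
F10 | step 18 | (1R,3S)-5-(4,5-dimethoxy-7-methylnaphthalen-1-yl)-6-methoxy-1,2,3-trimethyl-1,2,3,4-tetrahydroisoquinolin-8-ol | COc1cc(O)c2c(c1-c1ccc(OC)c3c(OC)cc(C)cc13)C[C@H](C)N(C)[C@@H]2C
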